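The earlier runs and the new flask are calculated from invented constants; noise was put on by code.

Starting complex (S) gives complex with one exchanged (A), then complex with two exchanged (B), and you want what stands after 12 h.

| setting | Tuesday's | Thursday's | flask |
|---|---|---|---|
| starting complex | 10 mM | 40 mM | 20 mM |
| gas | 4.9 mM (held) | 4.9 mM (held) | 4.9 mM (held) |
| remark | run made earlier | run made earlier |  |
| time |  |  | 12 h |

| run | time / h | starting complex / % | complex with two exchanged / % |
|---|---|---|---|
| Tuesday's | 0.500 | 19.6 | 8.4 |
| Tuesday's | 1.33 | 3.5 | 28.8 |
| Tuesday's | 3.00 | 2.6 | 33.1 |
| Tuesday's | 8.00 | 2.6 | 33.2 |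
| Thursday's | 2.00 | 10.3 | 10.9 |
| Thursday's | 4.00 | 8.0 | 11.8 |
| Thursday's | 5.00 | 8.3 | 14.2 |
| Thursday's | 8.00 | 9.5 | 13.0 |

(readings scatter by 0.5 percentage points)

- which holds at 12 h: what has brought the reaction to rest, or that it has not come to rest (it is still moving / all of the starting complex has reacted / forward and back rates have come level)
- part of the starting complex gone at 12 h
- the complex with two exchanged standing at 12 h, as a percentage of the starting complex charged
- the complex with one exchanged standing at 12 h, as a percentage of the starting complex charged

- at the start none of the gas is in solution
- the reaction counts as stopped when no species that holds the starting complex changes by six tenths of a point or more over the second half of the time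

Take A by difference and average the plateau readings. With the gas held, A/S is 24.7 on Tuesday but 9.12 on Thursday, so I infer that a freed leaving ligand (L) pushes back. Counting one L for each A and two for each B gives 13.1 mM on Tuesday and 41.8 mM on Thursday. In powers of ten, L rises 0.504 while A/S falls 0.433, about one for one. So take the rest quotient Q, the product (A/S)·L at rest with the gas held, an apparent equilibrium constant: 350 mM.

Your flask's charge is the geometric mean of the two charges, so I place L at 23.3 mM. That gives A/S = 15.0. B/A, placed the same way, is 0.292. My reckoning leaves S at 4.90%, A at 73.6% and B at 21.5%.

Turn it round. For S to vanish from the readings, A/S needs about two powers of ten. But each S reacted frees at least one L, so with L at the charge, Q puts A/S near 1.24 powers. To count as still moving, this flask must still be changing past 6.00 h, yet Tuesday's readings stand level from 3.00 h, and Thursday's starting complex falls no further after 4.00 h.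

The forecast says forward and back rates have come level, with 95.1% gone, 21.4% of B and 73.7% of A, since “these are equilibria rather than complete consumption”.

The flask gives forward and back rates have come level, with 95.4% gone, 21.6% of B and 73.7% of A.

    starting complex + incoming ligand ⇌ leaving ligand + complex with one exchanged (K = 76.0, k = 0.510 M⁻¹ s⁻¹)
    complex with one exchanged + incoming ligand ⇌ leaving ligand + complex with two exchanged (K = 1.40, k = 0.0610 M⁻¹ s⁻¹)
    gas ⇌ incoming ligand, rate k3*(csat - [incoming ligand]) (kL = 0.00210 s⁻¹)

In this flask the second exchange, both ways together, relaxes with a half-life of 0.0800 h, far shorter than the 12 h allowed. Its backward turnover is 98% of the forward one, and Q over the flask's 23.4 mM of L gives A/S = 15.0. For the neighbour with 34 mM charged, extending the runs' trend of L with charge gives 36.4 mM, so Q predicts A/S = 9.62. That neighbour computes to 77.7% of A over 7.60% of S, a ratio of 10.2.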